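Late in the summer flask, at −20 °C, Ux reads 0.4% of the charge at 720 min while Dx drifts from 18.3% to 16.8% over 360 min, so I keep a ledger of where the charged Ux went.

| flask | Ux | temperature | remark | time |
|---|---|---|---|---|
| summer | 0.23 M | −20 °C | the very flask that is asked about, followed so far |  |
| dawn | 0.46 M | −35 °C | run made earlier |  |
| flask | 0.23 M | −20 °C |  | 15 h |

| run | time / min | Dx / % | Ux / % |
|---|---|---|---|
| summer | 180 | 19.2 | 4.8 |
| summer | 360 | 18.3 | 0.4 |
| summer | 600 | 17.4 | 0.5 |
| summer | 720 | 16.8 | 0.4 |
| dawn | 8.00 | 0.3 | 98.3 |
| dawn | 20.0 | 2.3 | 95.7 |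
| dawn | 40.0 | 3.6 | 94.4 |
| dawn | 120 | 9.1 | 82.8 |

(scatter of a reading: 0.5 percentage points)

- red: at 15 h take out 90% of the Dx then present, then wait 15 h
- ochre: at 15 h add Ux, 50.0% of the amount charged, then wait 15 h
- violet: change nothing and wait 15 h more
- green: at 15 h raise the temperature by 25 K, then wait 15 h

- Dx, in percent of the Ux first charged, at 15 h
- the option that brings most further Dx ("none" if no option brings more than 2 percentage points) (red / ochre / violet / green / none)
- Dx present, with what was taken out counted in, in percent of the Ux first charged, after red
- Dx present, with what was taken out counted in, in percent of the Ux first charged, after violet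

- removed Dx is counted in
- the numbers in the tables scatter with a standard deviation of 0.5 percentage points
- additions bring no volume worth counting

The first entry is Ux left in the summer flask: 0.4%, less than the scatter of 0.5 percentage points. The second is Dx. Its drift of 1.5 points is twice the scatter of a difference of two readings, so I treat it as a small correction. Carried on in a straight line, it gives 16.1% at 15 h, while the mean of the late readings is 17.5%. The last reading lies between them, so I book 16.8% for now.

The third entry needs the dawn run, at −35 °C, which at 120 min has used 17.2% of its charge and shows 9.1% as Dx. Its booked share, the Dx found per Ux used (an apparent selectivity), reads 52.9%. I assume that it holds in the summer flask, where it books 52.7% to Dx. Of that, 16.8% is found, which leaves a gap of 36 points. The other 47 points I enter as Ux that went elsewhere, and the books close.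

The gap is far larger than the late drift, so I guess that it is a pool in balance with Dx. Then Dx holds 0.319 of Dx plus pool, and violet brings nothing. Red, after the remainder splits again in that ratio, reaches 27.1%, a gain of 10 points. Ochre, at the summer flask's found yield, gains 8.4 points, less than red. Warming I leave unpriced, so I lean to red.

The forecast, differing from me, gives 16.1% now, 15.8% after red and 13% after violet, and picks ochre, holding that “Only fresh Ux can make more Dx”.

The flask gives Dx 17.1% at 15 h, 17.1% after violet and 28.8% after red, and green is best, gaining 27 points against 12 points for red and 8.6 points for ochre.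

    Ux → Dx (k = 0.0120 min⁻¹, Ea = 82.0 kJ mol⁻¹)
    Ux → Ez (k = 4.90 × 10⁻⁴ min⁻¹, Ea = 91.0 kJ mol⁻¹)
    Zu → Vy (k = 0.0140 min⁻¹, Ea = 74.0 kJ mol⁻¹)
    Ux → Zu (k = 0.00460 min⁻¹, Ea = 77.0 kJ mol⁻¹)
    Dx ⇌ Zo (K = 3.10, k = 0.0220 min⁻¹, Ea = 69.0 kJ mol⁻¹, ΔH = −39.0 kJ mol⁻¹)
    (constants at −20 °C)

At 900 min Zo stands at 53.1%, more than my gap, and the Dx–Zo pair, by that step alone and both ways together, has a relaxation half-life of 23.8 min, short against 15 h. Green's gain of 27 points is less than the gap of 36 points.

In the neighbouring flask at −45 °C, Ux ends at 79.4%, so the booked share puts 10.9% in Dx. The computed Dx at the end of that flask is 10.3%.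

(All runs stem from a simulated flask for substances that don't exist; noise was put on by code.)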